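Ring B is assembled on the ester carbon that ring A already holds, instead of being introduced as a preformed acid. Ring B has its hindered carboxyl carbon C1 between C2–OMe and C6–Me, and a second oxygen at C4, meta to the first, that must stay free for ring C. One photochemical operation should deliver this pattern: an ester-substituted vinylketene, formed by Wolff shift, takes up methoxyacetylene, and 4π opening followed by 6π closure forges C1–C2, C3–C4 and C4–C5, so that C4–OH and C2–OMe differ by origin. The precursor is the ring A aryl ester of 2-diazo-4-methyl-3-oxopent-4-enoic acid, with the ring A phenol masked as a benzyl ether.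

Key step: step 8

Remark: the target has no stereocentre and no stereogenic double bond, so no enantiomer exists and no step sets configuration; the ring A 2-hydroxyl is carried as a benzyl ether from step 2 to step 12, so that no O–H group is present while carbene and ketene are generated.

Step 1
Reactants: 1 methyl orsellinate (methyl 2,4-dihydroxy-6-methylbenzoate)
Product: 2 methyl 4-(allyloxy)-2-hydroxy-6-methylbenzoate
Conditions: allyl bromide (1.05 equiv), K2CO3, acetone, rt
Reagents that add atoms: allyl bromide, C=CCBr
Why: Williamson etherification should take place at O-4 only, because the 2-OH is tied to the ester carbonyl by a hydrogen bond and is much less reactive towards one equivalent of halide under mild base.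

Step 2
Reactants: 2 methyl 4-(allyloxy)-2-hydroxy-6-methylbenzoate
Product: 3 methyl 4-(allyloxy)-2-(benzyloxy)-6-methylbenzoate
Conditions: BnBr, K2CO3, cat. KI, DMF, 60 °C
Reagents that add atoms: benzyl bromide, BrCc1ccccc1
Why: A Williamson etherification under more forcing conditions should benzylate the remaining chelated phenol, the allyl ether and the methyl ester being inert to carbonate.

Step 3
Reactants: 3 methyl 4-(allyloxy)-2-(benzyloxy)-6-methylbenzoate
Product: 4 methyl 2-(benzyloxy)-4-hydroxy-6-methylbenzoate
Conditions: Pd(PPh3)4 (cat.), morpholine, THF, rt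
Reagents that add atoms: none
Why: In this Tsuji–Trost deallylation Pd(0) ionises the aryl allyl ether and morpholine takes up the π-allyl fragment, which should leave the benzyl ether and the methyl ester untouched.

Step 4
Reactants: 5 Meldrum's acid; 6 methacryloyl chloride
Product: 7 5-(1-hydroxy-2-methylprop-2-en-1-ylidene)-2,2-dimethyl-1,3-dioxane-4,6-dione (methacryloyl Meldrum's acid, enol form)
Conditions: pyridine, CH2Cl2, 0 °C to rt; used crude after acid wash
Reagents that add atoms: none
Why: C-acylation of Meldrum's acid by an acid chloride with pyridine is a standard route to acyl Meldrum's acids, and the α-methyl group should slow conjugate addition to the acryloyl unit.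

Step 5
Reactants: 4 methyl 2-(benzyloxy)-4-hydroxy-6-methylbenzoate; 7 methacryloyl Meldrum's acid
Product: 9 methyl 2-(benzyloxy)-6-methyl-4-[(4-methyl-3-oxopent-4-enoyl)oxy]benzoate, via methacryloylketene 8 (not isolated)
Conditions: toluene, BHT (cat.), 90 °C
Reagents that add atoms: none
Why: Thermal fragmentation of the acyl Meldrum's acid releases acetone, CO2 and an acylketene, which the single free phenol of 4 should capture to give the aryl β-keto ester (acylketene transfer), while BHT suppresses radical polymerisation of the isopropenyl ketone.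

Step 6
Reactants: 9 methyl 2-(benzyloxy)-6-methyl-4-[(4-methyl-3-oxopent-4-enoyl)oxy]benzoate
Product: 10 methyl 2-(benzyloxy)-4-[(2-diazo-4-methyl-3-oxopent-4-enoyl)oxy]-6-methylbenzoate
Conditions: p-ABSA, Et3N, MeCN, 0 °C to rt
Reagents that add atoms: 4-acetamidobenzenesulfonyl azide (p-ABSA), CC(=O)Nc1ccc(cc1)S(=O)(=O)N=[N+]=[N-]
Why: In this Regitz diazo transfer the doubly activated methylene is deprotonated by triethylamine and attacks the sulfonyl azide, which hands over N2 and leaves as the sulfonamide.

Step 7
Reactants: 11 chloroacetaldehyde dimethyl acetal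
Product: 14 methoxyacetylene, via 1-chloro-2-methoxyethene 12 (not isolated), via sodium methoxyacetylide 13 (not isolated)
Conditions: NaNH2 (3 equiv), liq. NH3, −33 °C; evaporate NH3; sat. aq. NaCl, −70 °C to rt; distil into ClCH2CH2Cl at −20 °C (volatile and hazardous, kept as a cold solution behind a shield)
Reagents that add atoms: none
Why: Twofold base-induced elimination (methanol, then HCl) with sodium amide in liquid ammonia is the standard preparation of alkoxyacetylenes, the acetylide being protonated on aqueous quench.

Step 8
Reactants: 10 methyl 2-(benzyloxy)-4-[(2-diazo-4-methyl-3-oxopent-4-enoyl)oxy]-6-methylbenzoate; 14 methoxyacetylene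
Product: 19 ring A–B didepside phenol methyl 2-(benzyloxy)-4-[(4-hydroxy-2-methoxy-6-methylbenzoyl)oxy]-6-methylbenzoate, via vinylketene 15 (not isolated), via cyclobutenone 16 (not isolated), via dienylketene 17 (not isolated), via cyclohexadienone 18 (not isolated)
Conditions: 14 (8 equiv), hν (365 nm, Pyrex), ClCH2CH2Cl, 5 °C; then sealed tube, 80 °C
Reagents that add atoms: none
Why: Proposed new method: irradiation should expel N2 from 10 with 1,2-shift of the isopropenyl group from the ketone carbon (Wolff rearrangement) to give vinylketene 15, whose C=C adds methoxyacetylene in a polar [2+2] (alkyne CH to the ketene carbonyl carbon, C–OMe to the ester-bearing carbon) to give cyclobutenone 16, and warming should then open 16 by reversible 4π-electrocyclic cleavage to dienylketene 17, close it to dienone 18 and enolise that to phenol 19. The closest known reaction type is the Danheiser benzannulation in its photo-Wolff variant, in which α-diazo enones serve as vinylketene sources towards heteroatom-substituted alkynes; new here is the aryloxycarbonyl group on the diazo carbon, which makes the ketene an acylketene. Ring B is closed by a thermal 6π-electrocyclisation of 17 that joins the ketene carbon (C4) to the isopropenyl CH2 (C5), after the [2+2] has already set C1–C2 and C3–C4; the four-membered ring of 16 is transient. No stereocentre is created in the product, since the quaternary carbon of 16 forms as a racemate and becomes planar on ring opening, and because that opening is reversible both geometries of 17 should drain through the Z isomer that can cyclise. The step needs alkenyl and not aryloxy migration, which the much higher migratory aptitude of an sp2 carbon on a ketone over an alkoxy group on an ester should secure, and it needs [2+2] at the ketene C=C instead of hetero-[4+2] across the ester carbonyl, which the weak heterodiene character of an ester C=O and the strong polarisation of the ynol ether should favour, the same polarisation placing OMe at C2. Cold photolysis with excess alkyne and a benzylated ring A phenol means that no O–H group and little thermal diazo–alkyne cycloaddition compete while the ketene is formed, the phenol of 19 appearing only in the later thermal phase.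

Step 9
Reactants: 20 orsellinic acid
Product: 21 benzyl 2,4-bis(benzyloxy)-6-methylbenzoate
Conditions: BnBr (3.5 equiv), K2CO3, DMF, rt then 60 °C
Reagents that add atoms: benzyl bromide, BrCc1ccccc1
Why: Williamson alkylation should proceed at the carboxylate and the 4-OH at room temperature, which removes the risk of decarboxylation, and at the chelated 2-OH on warming.

Step 10
Reactants: 21 benzyl 2,4-bis(benzyloxy)-6-methylbenzoate
Product: 22 2,4-bis(benzyloxy)-6-methylbenzoic acid
Conditions: KOH, MeOH/dioxane/H2O, reflux; then aq. HCl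
Reagents that add atoms: potassium hydroxide, [K+].[OH-]
Why: Saponification of the hindered benzyl ester under forcing alkaline conditions should give the acid after acidification, the benzyl aryl ethers being inert to hydroxide.

Step 11
Reactants: 22 2,4-bis(benzyloxy)-6-methylbenzoic acid; 19 ring A–B didepside phenol
Product: 24 methyl 2-(benzyloxy)-4-({4-[(2,4-bis(benzyloxy)-6-methylbenzoyl)oxy]-2-methoxy-6-methylbenzoyl}oxy)-6-methylbenzoate, via acid chloride 23 (not isolated)
Conditions: (COCl)2, cat. DMF, CH2Cl2, 0 °C to rt, evaporate; then 19, Et3N, DMAP, CH2Cl2, rt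
Reagents that add atoms: none
Why: Acid chloride formation followed by DMAP-catalysed O-acylation of the only free phenol of 19 is a standard depside esterification, and the existing di-ortho-substituted aryl ester should be too hindered to transacylate.

Step 12
Reactants: 24 tribenzyl tridepside
Product: 25 methyl 4-({4-[(2,4-dihydroxy-6-methylbenzoyl)oxy]-2-methoxy-6-methylbenzoyl}oxy)-2-hydroxy-6-methylbenzoate (target)
Conditions: H2 (1 atm), 10% Pd/C, EtOAc/THF, rt
Reagents that add atoms: none
Why: Catalytic hydrogenolysis over palladium in an aprotic solvent should cleave the three benzyl aryl ethers, while the aryl esters and the methyl ester persist.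

Compound list
1 | methyl orsellinate (methyl 2,4-dihydroxy-6-methylbenzoate) | COC(=O)c1c(C)cc(O)cc1O | starting material
2 | methyl 4-(allyloxy)-2-hydroxy-6-methylbenzoate | COC(=O)c1c(C)cc(OCC=C)cc1O | intermediate
3 | methyl 4-(allyloxy)-2-(benzyloxy)-6-methylbenzoate | COC(=O)c1c(C)cc(OCC=C)cc1OCc1ccccc1 | intermediate
4 | methyl 2-(benzyloxy)-4-hydroxy-6-methylbenzoate | COC(=O)c1c(C)cc(O)cc1OCc1ccccc1 | intermediate
5 | Meldrum's acid (2,2-dimethyl-1,3-dioxane-4,6-dione) | CC1(C)OC(=O)CC(=O)O1 | starting material
6 | methacryloyl chloride | CC(=C)C(Cl)=O | starting material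
7 | 5-(1-hydroxy-2-methylprop-2-en-1-ylidene)-2,2-dimethyl-1,3-dioxane-4,6-dione | CC(=C)C(O)=C1C(=O)OC(C)(C)OC1=O | intermediate
8 | methacryloylketene (4-methylpenta-1,4-diene-1,3-dione), not isolated | CC(=C)C(=O)C=C=O | intermediate
9 | methyl 2-(benzyloxy)-6-methyl-4-[(4-methyl-3-oxopent-4-enoyl)oxy]benzoate | COC(=O)c1c(C)cc(OC(=O)CC(=O)C(C)=C)cc1OCc1ccccc1 | intermediate
10 | methyl 2-(benzyloxy)-4-[(2-diazo-4-methyl-3-oxopent-4-enoyl)oxy]-6-methylbenzoate (key-step precursor) | COC(=O)c1c(C)cc(OC(=O)C(=[N+]=[N-])C(=O)C(C)=C)cc1OCc1ccccc1 | intermediate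
11 | chloroacetaldehyde dimethyl acetal | COC(CCl)OC | starting material
12 | 1-chloro-2-methoxyethene (E/Z mixture), not isolated | COC=CCl | intermediate
13 | sodium methoxyacetylide, not isolated | [Na+].[C-]#COC | intermediate
14 | methoxyacetylene | COC#C | intermediate
15 | vinylketene: methyl 2-(benzyloxy)-6-methyl-4-{[3-methyl-2-(oxomethylidene)but-3-enoyl]oxy}benzoate, not isolated | COC(=O)c1c(C)cc(OC(=O)C(=C=O)C(C)=C)cc1OCc1ccccc1 | intermediate
16 | cyclobutenone: methyl 2-(benzyloxy)-4-{[2-methoxy-4-oxo-1-(prop-1-en-2-yl)cyclobut-2-ene-1-carbonyl]oxy}-6-methylbenzoate (racemic), not isolated | COC(=O)c1c(C)cc(OC(=O)C2(C(C)=C)C(OC)=CC2=O)cc1OCc1ccccc1 | intermediate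
17 | dienylketene: methyl 2-(benzyloxy)-4-{[(2Z)-3-methoxy-5-oxo-2-(prop-1-en-2-yl)penta-2,4-dienoyl]oxy}-6-methylbenzoate, not isolated | COC(=O)c1c(C)cc(OC(=O)/C(C(C)=C)=C(OC)/C=C=O)cc1OCc1ccccc1 | intermediate
18 | cyclohexadienone: methyl 2-(benzyloxy)-4-[(6-methoxy-2-methyl-4-oxocyclohexa-1,5-diene-1-carbonyl)oxy]-6-methylbenzoate, not isolated | COC(=O)c1c(C)cc(OC(=O)C2=C(C)CC(=O)C=C2OC)cc1OCc1ccccc1 | intermediate
19 | methyl 2-(benzyloxy)-4-[(4-hydroxy-2-methoxy-6-methylbenzoyl)oxy]-6-methylbenzoate (key-step product) | COC(=O)c1c(C)cc(OC(=O)c2c(C)cc(O)cc2OC)cc1OCc1ccccc1 | intermediate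
20 | orsellinic acid (2,4-dihydroxy-6-methylbenzoic acid) | Cc1cc(O)cc(O)c1C(=O)O | starting material
21 | benzyl 2,4-bis(benzyloxy)-6-methylbenzoate | Cc1cc(OCc2ccccc2)cc(OCc2ccccc2)c1C(=O)OCc1ccccc1 | intermediate
22 | 2,4-bis(benzyloxy)-6-methylbenzoic acid | Cc1cc(OCc2ccccc2)cc(OCc2ccccc2)c1C(=O)O | intermediate
23 | 2,4-bis(benzyloxy)-6-methylbenzoyl chloride, not isolated | Cc1cc(OCc2ccccc2)cc(OCc2ccccc2)c1C(Cl)=O | intermediate
24 | methyl 2-(benzyloxy)-4-({4-[(2,4-bis(benzyloxy)-6-methylbenzoyl)oxy]-2-methoxy-6-methylbenzoyl}oxy)-6-methylbenzoate | COC(=O)c1c(C)cc(OC(=O)c2c(C)cc(OC(=O)c3c(C)cc(OCc4ccccc4)cc3OCc3ccccc3)cc2OC)cc1OCc1ccccc1 | intermediate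
25 | methyl 4-({4-[(2,4-dihydroxy-6-methylbenzoyl)oxy]-2-methoxy-6-methylbenzoyl}oxy)-2-hydroxy-6-methylbenzoate | COC(=O)c1c(C)cc(OC(=O)c2c(C)cc(OC(=O)c3c(C)cc(O)cc3O)cc2OC)cc1O | target

Total step count: 12. Longest linear sequence: 8 steps (1, 2, 3, 5, 6, 8, 11, 12) from methyl orsellinate.

Steps most likely to fail

1. Step 8 (proposed new method). Several processes could divert it:
- the excited diazo compound may react as a carbene or isomerise instead of undergoing the Wolff shift;
- the diazo group may add thermally to the ynol ether as a dipole;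
- the acylketene may be consumed by hetero-[4+2] capture or dimerisation;
- the aryl esters may undergo photo-Fries rearrangement;
- residual ketene may acylate the newly formed phenol.

The fallback gives up the benzannulation and builds the A–B ester by known acylation chemistry. It sets out from 2 and 4 and comes back at 19. Compound 2 is O-methylated (MeI, K2CO3, DMF) to methyl 4-(allyloxy)-2-methoxy-6-methylbenzoate F1. Saponification (KOH, aq. MeOH, reflux) gives 4-(allyloxy)-2-methoxy-6-methylbenzoic acid F2. Oxalyl chloride with cat. DMF converts this into 4-(allyloxy)-2-methoxy-6-methylbenzoyl chloride F3, which is coupled with phenol 4 (Et3N, DMAP, CH2Cl2) to methyl 4-{[4-(allyloxy)-2-methoxy-6-methylbenzoyl]oxy}-2-(benzyloxy)-6-methylbenzoate F4. Deallylation with Pd(PPh3)4 and morpholine should then free the ring B phenol and give 19.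

2. Step 5. The acylketene may dimerise faster than a moderately nucleophilic phenol captures it, and the isopropenyl β-keto ester may polymerise or self-condense by Michael addition at 90 °C.

The fallback avoids any β-keto ester with a free methylene and makes steps 4 to 6 unnecessary. It sets out from 4 and comes back at 10. Phenol 4 is acylated with bromoacetyl bromide and pyridine to methyl 2-(benzyloxy)-4-[(bromoacetyl)oxy]-6-methylbenzoate F5. N,N'-Ditosylhydrazine and DBU convert this into the aryl diazoacetate methyl 2-(benzyloxy)-4-[(diazoacetyl)oxy]-6-methylbenzoate F6. DBU-catalysed aldol-type addition of F6 to methacrolein should give racemic methyl 2-(benzyloxy)-4-[(2-diazo-3-hydroxy-4-methylpent-4-enoyl)oxy]-6-methylbenzoate F7, and oxidation with IBX in DMSO should give 10.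

3. Step 11. Acyl transfer from the di-ortho-substituted acid chloride may be slow, so that conversion stalls or base- and DMAP-mediated acyl migration scrambles the existing depside ester.

The fallback uses a less hindered ring C donor with a free chelated 2-hydroxyl and a base-free condensation. It sets out from 20 and 19 and comes back at 25. Orsellinic acid 20 is benzylated at the carboxylate and at O-4 only (BnBr, 2 equiv, KHCO3, DMF, rt) to benzyl 4-(benzyloxy)-2-hydroxy-6-methylbenzoate F8. Saponification gives 4-(benzyloxy)-2-hydroxy-6-methylbenzoic acid F9. DCC-mediated condensation of F9 with 19 in toluene should give methyl 2-(benzyloxy)-4-({4-[(4-(benzyloxy)-2-hydroxy-6-methylbenzoyl)oxy]-2-methoxy-6-methylbenzoyl}oxy)-6-methylbenzoate F10, and hydrogenolysis (H2, Pd/C, EtOAc) of its two benzyl ethers should give 25 directly.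

Further compounds
F1 | step 8 | methyl 4-(allyloxy)-2-methoxy-6-methylbenzoate | COC(=O)c1c(C)cc(OCC=C)cc1OC
F2 | step 8 | 4-(allyloxy)-2-methoxy-6-methylbenzoic acid | OC(=O)c1c(C)cc(OCC=C)cc1OC
F3 | step 8 | 4-(allyloxy)-2-methoxy-6-methylbenzoyl chloride | ClC(=O)c1c(C)cc(OCC=C)cc1OC
F4 | step 8 | methyl 4-{[4-(allyloxy)-2-methoxy-6-methylbenzoyl]oxy}-2-(benzyloxy)-6-methylbenzoate | COC(=O)c1c(C)cc(OC(=O)c2c(C)cc(OCC=C)cc2OC)cc1OCc1ccccc1
F5 | step 5 | methyl 2-(benzyloxy)-4-[(bromoacetyl)oxy]-6-methylbenzoate | COC(=O)c1c(C)cc(OC(=O)CBr)cc1OCc1ccccc1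
F6 | step 5 | methyl 2-(benzyloxy)-4-[(diazoacetyl)oxy]-6-methylbenzoate | COC(=O)c1c(C)cc(OC(=O)C=[N+]=[N-])cc1OCc1ccccc1
F7 | step 5 | methyl 2-(benzyloxy)-4-[(2-diazo-3-hydroxy-4-methylpent-4-enoyl)oxy]-6-methylbenzoate (racemic) | COC(=O)c1c(C)cc(OC(=O)C(=[N+]=[N-])C(O)C(C)=C)cc1OCc1ccccc1
F8 | step 11 | benzyl 4-(benzyloxy)-2-hydroxy-6-methylbenzoate | Cc1cc(OCc2ccccc2)cc(O)c1C(=O)OCc1ccccc1
F9 | step 11 | 4-(benzyloxy)-2-hydroxy-6-methylbenzoic acid | Cc1cc(OCc2ccccc2)cc(O)c1C(=O)O
F10 | step 11 | methyl 2-(benzyloxy)-4-({4-[(4-(benzyloxy)-2-hydroxy-6-methylbenzoyl)oxy]-2-methoxy-6-methylbenzoyl}oxy)-6-methylbenzoate | COC(=O)c1c(C)cc(OC(=O)c2c(C)cc(OC(=O)c3c(C)cc(OCc4ccccc4)cc3O)cc2OC)cc1OCc1ccccc1
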